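| flask | X | E | remark | time |
|---|---|---|---|---|
| beta | 0.10 M | 0.042 M | run made earlier |  |
| theta | 0.10 M | 0.066 M | run made earlier |  |
| zeta | 0.050 M | 0.030 M | run made earlier |  |
| flask | 0.10 M | 0.0300 M |  | 5.0 h |

| run | time / h | J / % | G / % |
|---|---|---|---|
| beta | 0.333 | 2.5 | 0.6 |
| beta | 0.667 | 6.4 | 0.8 |
| beta | 1.50 | 15.6 | 3.4 |
| beta | 4.00 | 41.6 | 1.2 |
| theta | 1.00 | 9.1 | 1.2 |
| theta | 2.00 | 20.7 | 0.5 |
| theta | 3.00 | 31.6 | 2.0 |
| theta | 4.00 | 41.2 | 0.6 |
| zeta | 0.500 | 7.5 | 2.6 |
| zeta | 1.33 | 27.3 | 3.8 |
| zeta | 2.50 | 51.5 | 2.8 |
| zeta | 4.00 | 83.8 | 3.7 |

(standard deviation of a reading: 1 percentage point)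

1. J at 5.0 h, in percent of the X charged
2. concentration of G in solution at 5.0 h, in percent of saturation

Count every run in fractions of the flask's charge of X before reading a slope. So counted, J at the last reading stands at 41.6 % in the beta run, 41.2 % in the theta run and 41.9 % in the zeta run, although E in the theta run is twice that in the zeta run and X in the zeta run is half that in the theta run.

Between its first and last readings the zeta run climbs by 0.109 /h, steeper than the other two runs; call this the hourly take, the fraction of the charge turned into J per hour, a zero-order rate as read.

Held over the whole 5.0 h from zero, the take gives an upper estimate of 54.5 % for J in the flask. Started instead from the beta reading at 4.00 h, raised by one scatter of 1 percentage point, it brings that upper estimate down to 53.5 %. The theta run has the lowest average from zero, and that average, carried to 5.0 h, gives a lower estimate of 51.5 %.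

Now put the first answer back: the flask then still holds 46.5 % of its charge as something other than J, more than the 8.10 % at which the zeta run was still climbing, so the second round leaves the bracket where it stands. The reckoning commits to its middle, 52.5 %, and offers no figure for saturation.

The forecast gives 52 % of J, inside the bracket, and 90 % of saturation, reading the flask as “a solution held near saturation by excess solid”.

The flask gives 53.3 % of J, with G at 6.92 % of saturation.

    G → J, rate k1*[G]/(1 + ([G]/sat1)) (32.9 mM, k = 0.00266 /s)
    X ⇌ G, rate k2*(cs2 - [G]) while solid is left; crystals form when [G] > cs2 (solubility = 17.0 mM, k = 1.97 × 10⁻⁴ /s)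
    G + E → D (k = 0.00290 /M/s)

The going into solution of X can deliver at most 60.3 % of the charge by 5.0 h into a solution kept empty, and the hourly take over that time comes to 90.4 % of this ceiling. Carried to the neighbouring flask read at 3.0 h, the take gives 32.7 %, and that flask holds 31.5 % of J.

The earlier runs and the new flask come from a simulation with constants of no real substance, noise included.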